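**Strategy.** The plan cuts the spiro 1,3-dioxan-4-one into a caged β-hydroxy acid and a 2-hydroxy-1,4-benzoquinone. Carbocyclic ring A (CH-prenyl carbon, two para ketone carbons, the enol-ether C=C shared with the 2H-pyran, spiro ketal carbon) is a quinone that has added O–H across one C=C. The para carbonyl pair and the pyran-fused C=C come from a pyran-fused cyclobutenedione. Its adduct with an α-ethoxyvinyllithium, a 4-alkenyl-4-hydroxycyclobutenone, expands in one thermal operation to the fully substituted six-membered ring A (strain-driven electrocyclic opening to a vinylketene, 6π closure, oxidation). The cage comes from a Claisen/Diels–Alder cascade and is resolved. Acylation of the hydroxyquinone and oxa-Michael closure set the last two stereocentres.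

Key step: step 6

Remark: tert-butyl 2-methylbut-3-en-2-yl carbonate is taken as a purchasable reagent (otherwise one step from 2-methylbut-3-en-2-ol and Boc2O).
Remark: the natural configuration at the spiro carbon and at the adjacent CH-prenyl carbon is taken to be the thermodynamically preferred one, as expected for centres formed by reversible conjugate addition and enolisation.

**Ring A fragment**

Step 1
Reactants: 1 diisopropyl squarate (3,4-diisopropoxycyclobut-3-ene-1,2-dione); 2 2-methylbut-3-yn-2-ol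
Product: 4 3-(3-hydroxy-3-methylbut-1-yn-1-yl)-4-isopropoxycyclobut-3-ene-1,2-dione, via carbinol adduct 3 (not isolated)
Conditions: 2, n-BuLi (2.1 equiv), THF, −78 °C; then 1, −78 °C; NH4Cl (aq); crude 3, 12 M HCl (cat.), CH2Cl2, 23 °C
Reagents that add atoms: none
Why: The acetylide carbon of the dilithiated alkynol adds 1,2 to a squarate carbonyl, and catalytic HCl then ionises the ring carbinol and transposes the allylic system with loss of isopropanol (Liebeskind–Moore cyclobutenedione synthesis).

Step 2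
Reactants: 4 3-(3-hydroxy-3-methylbut-1-yn-1-yl)-4-isopropoxycyclobut-3-ene-1,2-dione
Product: 6 3,3-dimethyl-2-oxabicyclo[4.2.0]octa-1(6),4-diene-7,8-dione, via cis-alkenyl dione 5 (not isolated)
Conditions: H2 (1 atm), Pd/CaCO3 poisoned with Pb(OAc)2, quinoline, EtOAc, 23 °C; then PPTS (cat.), CH2Cl2, 23 °C
Reagents that add atoms: none
Why: Cis-selective semihydrogenation brings the tertiary hydroxyl within reach of the isopropoxy-bearing ring carbon, and acid-catalysed intramolecular vinylogous transesterification (addition–elimination through a six-membered transition state) closes the 2H-pyran with loss of isopropanol, the open dienone valence isomer being a strained trione that should not be populated.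

Step 3
Reactants: 7 ethoxyethyne; 8 1-bromo-3-methylbut-2-ene (prenyl bromide)
Product: 9 1-ethoxy-5-methylhex-4-en-1-yne
Conditions: 7, n-BuLi, THF, −78 °C; then 8, HMPA, −78 to 23 °C
Reagents that add atoms: none
Why: Lithium ethoxyacetylide is alkylated in an SN2 reaction at the primary carbon of the allylic bromide, HMPA supplying the nucleophilicity this weakly reactive acetylide needs.

Step 4
Reactants: 9 1-ethoxy-5-methylhex-4-en-1-yne
Product: 10 tributyl[(1E)-1-ethoxy-5-methylhexa-1,4-dien-1-yl]stannane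
Conditions: Bu3SnH, Pd(PPh3)4 (2 mol%), THF, 0 °C
Reagents that add atoms: tributyltin hydride, CCCC[SnH](CCCC)CCCC
Why: Palladium-catalysed hydrostannation of a 1-alkoxyalkyne is a syn addition that places tin on the oxygen-bearing carbon, so the E stannane with ethoxy cis to the allylic CH2 should result.

Step 5
Reactants: 10 tributyl[(1E)-1-ethoxy-5-methylhexa-1,4-dien-1-yl]stannane; 6 3,3-dimethyl-2-oxabicyclo[4.2.0]octa-1(6),4-diene-7,8-dione
Product: 12 8-[(1Z)-1-ethoxy-5-methylhexa-1,4-dien-1-yl]-8-hydroxy-3,3-dimethyl-2-oxabicyclo[4.2.0]octa-1(6),4-dien-7-one (racemate), via vinyllithium 11 (not isolated)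
Conditions: 10, n-BuLi, THF, −78 °C; then 6, −78 °C; NH4Cl (aq)
Reagents that add atoms: none
Why: Tin–lithium exchange proceeds with retention, and the α-ethoxyvinyllithium adds 1,2 to carbonyl C8 next to the oxygen-bearing ring carbon because carbonyl C7 is deactivated as a vinylogous ester (the usual regiochemistry of 3-alkoxycyclobutenediones); the new carbinol centre is racemic and is destroyed in step 6.

Step 6
Reactants: 12 8-[(1Z)-1-ethoxy-5-methylhexa-1,4-dien-1-yl]-8-hydroxy-3,3-dimethyl-2-oxabicyclo[4.2.0]octa-1(6),4-dien-7-one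
Product: 16 7-ethoxy-2,2-dimethyl-6-(3-methylbut-2-en-1-yl)-2H-chromene-5,8-dione, via vinylketene 13 (not isolated), via cyclohexadienone 14 (not isolated), via hydroquinone 15 (not isolated)
Conditions: PhMe, 110 °C; then Ag2O, MgSO4, 23 °C
Reagents that add atoms: none
Why: Heating opens the strained cyclobutenone by conrotatory 4π-electrocyclic cleavage of the bond between the carbinol carbon and the ring carbonyl, the hydroxyl rotating outward so that the ethoxydienyl arm lies cis to the new ketene in 13; disrotatory 6π-electrocyclisation then bonds the ketene carbon to the prenyl-bearing vinyl terminus to give 14, which enolises to hydroquinone 15 and is dehydrogenated by Ag2O to quinone 16. The closest known reaction type is the Moore ring expansion of 4-alkenyl-4-hydroxycyclobutenones to hydroquinones and quinones. The only ring closed is the six-membered carbocycle, by thermal 6π-electrocyclisation, while the 2H-pyran is carried through intact. No stereocentre survives the step, because the sp3 carbon of 14 is lost on enolisation. The step needs the arm cis to the ketene, which the outward torquoselectivity of the hydroxyl secures (it also suppresses closure of the hydroxyl onto the ketene to a butenolide), and the right placement of substituents, which step 5 secures: the ethoxy carbon ends next to the carbonyl flanking the pyran oxygen and the prenyl carbon next to the other carbonyl. Release of four-ring strain and aromatisation should make the sequence irreversible.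

Step 7
Reactants: 16 7-ethoxy-2,2-dimethyl-6-(3-methylbut-2-en-1-yl)-2H-chromene-5,8-dione
Product: 17 7-hydroxy-2,2-dimethyl-6-(3-methylbut-2-en-1-yl)-2H-chromene-5,8-dione
Conditions: LiOH (1 M aq), THF, 0 °C; then 1 M HCl
Reagents that add atoms: lithium hydroxide (aqueous), [Li+].[OH-]
Why: Hydroxide adds to the ethoxy-bearing vinylogous ester carbon and expels ethoxide (addition–elimination), whereas a tetrahedral intermediate at the pyran-oxygen carbon would have to expel a tethered tertiary alkoxide and should therefore revert.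

**Caged hydroxy acid**

Step 8
Reactants: 18 2,3,4-trihydroxybenzoic acid
Product: 19 4-methoxybenzyl 2,3,4-trihydroxybenzoate
Conditions: 4-methoxybenzyl chloride (1.05 equiv), KHCO3, DMF, 23 °C
Reagents that add atoms: 4-methoxybenzyl chloride, COc1ccc(CCl)cc1
Why: Under bicarbonate only the carboxylic acid is deprotonated, so SN2 alkylation gives the ester and leaves the three phenols free.

Step 9
Reactants: 19 4-methoxybenzyl 2,3,4-trihydroxybenzoate
Product: 20 4-methoxybenzyl 2-hydroxy-3,4-bis[(2-methylbut-3-en-2-yl)oxy]benzoate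
Conditions: tert-butyl 2-methylbut-3-en-2-yl carbonate (2.3 equiv), Pd(PPh3)4 (5 mol%), THF, 0 to 23 °C
Reagents that add atoms: tert-butyl 2-methylbut-3-en-2-yl carbonate, CC(C)(C)OC(=O)OC(C)(C)C=C
Why: Palladium-catalysed decarboxylative allylic etherification (Tsuji–Trost type) alkylates phenols at the tertiary terminus of the 1,1-dimethylallyl unit, and the 2-hydroxyl, hydrogen-bonded to the ester carbonyl, is the least reactive and should stay free.

Step 10
Reactants: 20 4-methoxybenzyl 2-hydroxy-3,4-bis[(2-methylbut-3-en-2-yl)oxy]benzoate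
Product: 22 4-methoxybenzyl 2,5-dihydroxy-3,4-bis[(2-methylbut-3-en-2-yl)oxy]benzoate, via quinone 21 (not isolated)
Conditions: PhI(OAc)2 (2.2 equiv), MeCN/H2O, 0 °C; then Na2S2O4 (aq)
Reagents that add atoms: water, O
Why: PhI(OAc)2 oxidises the phenol to a phenoxenium equivalent that water captures at the free para position and that is oxidised further to the para-quinone, which Na2S2O4 reduces to the hydroquinone (net para-hydroxylation of a phenol).

Step 11
Reactants: 22 4-methoxybenzyl 2,5-dihydroxy-3,4-bis[(2-methylbut-3-en-2-yl)oxy]benzoate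
Product: 23 4-methoxybenzyl 2,5-bis[(4-methoxybenzyl)oxy]-3,4-bis[(2-methylbut-3-en-2-yl)oxy]benzoate
Conditions: 4-methoxybenzyl chloride (2.5 equiv), K2CO3, n-Bu4NI (cat.), DMF, 50 °C
Reagents that add atoms: 4-methoxybenzyl chloride, COc1ccc(CCl)cc1
Why: Williamson etherification of both phenols, the chelated one needing iodide catalysis and mild warming, masks the two oxygens that become the bridgehead hydroxyls.

Step 12
Reactants: 23 4-methoxybenzyl 2,5-bis[(4-methoxybenzyl)oxy]-3,4-bis[(2-methylbut-3-en-2-yl)oxy]benzoate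
Product: 25 4-methoxybenzyl 1,7-bis[(4-methoxybenzyl)oxy]-5,5-dimethyl-3-(3-methylbut-2-en-1-yl)-2-oxo-4-oxatricyclo[4.3.1.0(3,7)]dec-8-ene-8-carboxylate (racemate), via Claisen dienone 24 (not isolated)
Conditions: DMF, 120 °C
Reagents that add atoms: none
Why: The 1,1-dimethylallyl ether para to the ester undergoes aromatic Claisen rearrangement to the neighbouring oxygen-bearing carbon (the ester weakens that C–O bond), and the resulting 2,4-cyclohexadienone is trapped by intramolecular Diels–Alder addition of the remaining 1,1-dimethylallyl vinyl group, whose two-atom tether allows only one relative configuration of the four new stereocentres (Claisen/Diels–Alder cascade), the product being racemic.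

Step 13
Reactants: 25 racemic caged tris(4-methoxybenzyl) compound
Product: 26 the single enantiomer of 25 with the cage configuration of the target
Conditions: preparative SFC, amylose tris(3,5-dimethylphenylcarbamate) on silica, CO2/MeOH
Reagents that add atoms: none
Why: Chromatography on a chiral stationary phase separates the enantiomers, and the one with the target cage configuration (to be assigned by X-ray analysis of a crystalline derivative) is carried on, which fixes the absolute configuration of the four cage stereocentres.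

Step 14
Reactants: 26 enantiopure caged tris(4-methoxybenzyl) compound
Product: 27 1,7-dihydroxy-5,5-dimethyl-3-(3-methylbut-2-en-1-yl)-2-oxo-4-oxatricyclo[4.3.1.0(3,7)]dec-8-ene-8-carboxylic acid (single enantiomer)
Conditions: TFA/CH2Cl2 (1:9), anisole, 0 °C
Reagents that add atoms: none
Why: TFA ionises the 4-methoxybenzyl ester and both 4-methoxybenzyl ethers to the stabilised benzylic cation, which anisole traps, while the bridgehead carbinols cannot ionise and the β-hydroxy ketone is never exposed to base.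

**Union**

Step 15
Reactants: 27 caged dihydroxy acid; 17 7-hydroxy-2,2-dimethyl-6-(3-methylbut-2-en-1-yl)-2H-chromene-5,8-dione
Product: 29 CNP0222516.1, via acyloxyquinone 28 (not isolated)
Conditions: EDC·HCl, DMAP (cat.), CH2Cl2, 0 to 23 °C; then CSA (0.5 equiv), 23 °C
Reagents that add atoms: none
Why: Carbodiimide activation should give the 7-acyloxyquinone 28 (a vinylogous anhydride), whose acyloxy-bearing carbon is the β-carbon of the C5 enone, and acid then promotes 6-exo oxa-Michael addition of the cage bridgehead hydroxyl to that carbon followed by protonation at C6; both new stereocentres are under thermodynamic control through reversible conjugate addition and enolisation, and the expected outcome is the spiro epimer with the CH-prenyl carbon on the side of the prenyl-bearing cage carbon and the prenyl group anti to the cage ether oxygen.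

**Compound list**

1 | diisopropyl squarate (3,4-diisopropoxycyclobut-3-ene-1,2-dione) | CC(C)OC1=C(OC(C)C)C(=O)C1=O | starting material
2 | 2-methylbut-3-yn-2-ol | CC(C)(O)C#C | starting material
3 | 4-hydroxy-4-(3-hydroxy-3-methylbut-1-yn-1-yl)-2,3-diisopropoxycyclobut-2-en-1-one (racemate) | CC(C)OC1=C(OC(C)C)C(O)(C#CC(C)(C)O)C1=O | intermediate
4 | 3-(3-hydroxy-3-methylbut-1-yn-1-yl)-4-isopropoxycyclobut-3-ene-1,2-dione | CC(C)OC1=C(C#CC(C)(C)O)C(=O)C1=O | intermediate
5 | 3-[(1Z)-3-hydroxy-3-methylbut-1-en-1-yl]-4-isopropoxycyclobut-3-ene-1,2-dione | CC(C)OC1=C(/C=C\C(C)(C)O)C(=O)C1=O | intermediate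
6 | 3,3-dimethyl-2-oxabicyclo[4.2.0]octa-1(6),4-diene-7,8-dione (2H-pyran-fused cyclobutenedione) | CC1(C)C=CC2=C(O1)C(=O)C2=O | intermediate
7 | ethoxyethyne | CCOC#C | starting material
8 | 1-bromo-3-methylbut-2-ene | CC(C)=CCBr | starting material
9 | 1-ethoxy-5-methylhex-4-en-1-yne | CCOC#CCC=C(C)C | intermediate
10 | tributyl[(1E)-1-ethoxy-5-methylhexa-1,4-dien-1-yl]stannane | CCO/C(=C\CC=C(C)C)[Sn](CCCC)(CCCC)CCCC | intermediate
11 | [(1Z)-1-ethoxy-5-methylhexa-1,4-dien-1-yl]lithium (ethoxy cis to the allylic CH2) | CCO/C([Li])=C\CC=C(C)C | intermediate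
12 | 8-[(1Z)-1-ethoxy-5-methylhexa-1,4-dien-1-yl]-8-hydroxy-3,3-dimethyl-2-oxabicyclo[4.2.0]octa-1(6),4-dien-7-one (racemate) | CCO/C(=C\CC=C(C)C)C1(O)C2=C(C=CC(C)(C)O2)C1=O | intermediate
13 | {6-[2-ethoxy-1-hydroxy-6-methylhepta-2,5-dien-1-ylidene]-2,2-dimethyl-2H-pyran-5(6H)-ylidene}methanone (vinylketene) | CCO/C(=C\CC=C(C)C)C(O)=C1OC(C)(C)C=CC1=C=O | intermediate
14 | 7-ethoxy-8-hydroxy-2,2-dimethyl-6-(3-methylbut-2-en-1-yl)-2H-chromen-5(6H)-one (racemate) | CCOC1=C(O)C2=C(C=CC(C)(C)O2)C(=O)C1CC=C(C)C | intermediate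
15 | 7-ethoxy-2,2-dimethyl-6-(3-methylbut-2-en-1-yl)-2H-chromene-5,8-diol | CCOc1c(CC=C(C)C)c(O)c2C=CC(C)(C)Oc2c1O | intermediate
16 | 7-ethoxy-2,2-dimethyl-6-(3-methylbut-2-en-1-yl)-2H-chromene-5,8-dione | CCOC1=C(CC=C(C)C)C(=O)C2=C(OC(C)(C)C=C2)C1=O | intermediate
17 | 7-hydroxy-2,2-dimethyl-6-(3-methylbut-2-en-1-yl)-2H-chromene-5,8-dione | CC(C)=CCC1=C(O)C(=O)C2=C(C=CC(C)(C)O2)C1=O | intermediate
18 | 2,3,4-trihydroxybenzoic acid | OC(=O)c1ccc(O)c(O)c1O | starting material
19 | 4-methoxybenzyl 2,3,4-trihydroxybenzoate | COc1ccc(COC(=O)c2ccc(O)c(O)c2O)cc1 | intermediate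
20 | 4-methoxybenzyl 2-hydroxy-3,4-bis[(2-methylbut-3-en-2-yl)oxy]benzoate | COc1ccc(COC(=O)c2ccc(OC(C)(C)C=C)c(OC(C)(C)C=C)c2O)cc1 | intermediate
21 | 4-methoxybenzyl 4,5-bis[(2-methylbut-3-en-2-yl)oxy]-3,6-dioxocyclohexa-1,4-diene-1-carboxylate | COc1ccc(COC(=O)C2=CC(=O)C(OC(C)(C)C=C)=C(OC(C)(C)C=C)C2=O)cc1 | intermediate
22 | 4-methoxybenzyl 2,5-dihydroxy-3,4-bis[(2-methylbut-3-en-2-yl)oxy]benzoate | COc1ccc(COC(=O)c2cc(O)c(OC(C)(C)C=C)c(OC(C)(C)C=C)c2O)cc1 | intermediate
23 | 4-methoxybenzyl 2,5-bis[(4-methoxybenzyl)oxy]-3,4-bis[(2-methylbut-3-en-2-yl)oxy]benzoate | COc1ccc(COC(=O)c2cc(OCc3ccc(OC)cc3)c(OC(C)(C)C=C)c(OC(C)(C)C=C)c2OCc2ccc(OC)cc2)cc1 | intermediate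
24 | 4-methoxybenzyl 2,5-bis[(4-methoxybenzyl)oxy]-3-(3-methylbut-2-en-1-yl)-3-[(2-methylbut-3-en-2-yl)oxy]-4-oxocyclohexa-1,5-diene-1-carboxylate (racemate; the enantiomer leading to 26 is drawn) | COc1ccc(COC(=O)C2=C(OCc3ccc(OC)cc3)[C@@](CC=C(C)C)(OC(C)(C)C=C)C(=O)C(OCc3ccc(OC)cc3)=C2)cc1 | intermediate
25 | 4-methoxybenzyl 1,7-bis[(4-methoxybenzyl)oxy]-5,5-dimethyl-3-(3-methylbut-2-en-1-yl)-2-oxo-4-oxatricyclo[4.3.1.0(3,7)]dec-8-ene-8-carboxylate (racemate; the enantiomer carried on is drawn) | COc1ccc(COC(=O)C2=C[C@]3(OCc4ccc(OC)cc4)C[C@H]4C(C)(C)O[C@@](CC=C(C)C)(C3=O)[C@@]24OCc2ccc(OC)cc2)cc1 | intermediate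
26 | the same ester as 25, single enantiomer with the cage configuration of the target | COc1ccc(COC(=O)C2=C[C@]3(OCc4ccc(OC)cc4)C[C@H]4C(C)(C)O[C@@](CC=C(C)C)(C3=O)[C@@]24OCc2ccc(OC)cc2)cc1 | intermediate
27 | 1,7-dihydroxy-5,5-dimethyl-3-(3-methylbut-2-en-1-yl)-2-oxo-4-oxatricyclo[4.3.1.0(3,7)]dec-8-ene-8-carboxylic acid, single enantiomer with the cage configuration of the target | OC(=O)C1=C[C@]2(O)C[C@H]3C(C)(C)O[C@@](CC=C(C)C)(C2=O)[C@@]13O | intermediate
28 | 2,2-dimethyl-6-(3-methylbut-2-en-1-yl)-5,8-dioxo-5,8-dihydro-2H-chromen-7-yl ester of acid 27 | CC(C)=CCC1=C(OC(=O)C2=C[C@]3(O)C[C@H]4C(C)(C)O[C@@](CC=C(C)C)(C3=O)[C@@]24O)C(=O)C2=C(C=CC(C)(C)O2)C1=O | intermediate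
29 | CNP0222516.1: spiro ketal-lactone in which C7 of the 6-prenyl-2,2-dimethyl-6,7-dihydro-2H-chromene-5,8-dione is the ketal carbon of a 1,3-dioxin-4-one closed by the carboxyl and the C7 oxygen of the cage of 27 | CC(C)=CC[C@H]1C(=O)C2=C(OC(C)(C)C=C2)C(=O)[C@@]12OC(=O)C1=C[C@]3(O)C[C@H]4C(C)(C)O[C@@](CC=C(C)C)(C3=O)[C@@]14O2 | target

Total step count: 15. Longest linear sequence: 8 steps (steps 8 to 15).

**Steps most likely to fail**

Step 15. The hindered bridgehead hydroxyl may fail to add to the acyloxy-bearing quinone carbon before the vinylogous anhydride is hydrolysed or trans-acylated, and equilibration may stall at the wrong spiro epimer. The fallback sets out from 17 and 22 and comes back at 29; it makes the ether bond to the future spiro carbon first, on flat partners, and builds the cage afterwards. Oxalyl chloride with catalytic DMF converts 17 into 7-chloro-2,2-dimethyl-6-(3-methylbut-2-en-1-yl)-2H-chromene-5,8-dione F1. Compound 22 is etherified only at its non-chelated 5-hydroxyl (4-methoxybenzyl chloride, K2CO3, acetone, 23 °C) to give 4-methoxybenzyl 2-hydroxy-5-[(4-methoxybenzyl)oxy]-3,4-bis[(2-methylbut-3-en-2-yl)oxy]benzoate F2. The phenoxide of F2 displaces chloride from F1 by addition–elimination (Cs2CO3, MeCN, 0 °C) to give the aryloxyquinone F3. Heating in toluene at 110 °C runs the same Claisen/Diels–Alder cascade to the caged quinone F4, formed as a racemate and resolved on a chiral stationary phase. TFA/anisole then removes both 4-methoxybenzyl groups to give the seco acid F5, whose carboxyl should add under the same acid to the alkoxy-bearing quinone carbon to give 29.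

Step 2. Over-reduction of the electron-poor alkyne, or failure of the pyran closure because the fused dienedione is too strained to form or to survive, would stop the route. The fallback sets out from 1 and 10 and comes back at 17; it keeps the ring expansion but closes the pyran afterwards on the unstrained quinone. Reduction of 1 with LiAlH(O-t-Bu)3 gives 4-hydroxy-2,3-diisopropoxycyclobut-2-en-1-one F6, which HCl rearranges to 3-isopropoxycyclobut-3-ene-1,2-dione F7. Vinyllithium 11 (from 10) adds to the carbonyl next to the alkoxy carbon to give 4-[(1Z)-1-ethoxy-5-methylhexa-1,4-dien-1-yl]-4-hydroxy-3-isopropoxycyclobut-2-en-1-one F8. The same thermal ring expansion gives 2-ethoxy-6-isopropoxy-3-(3-methylbut-2-en-1-yl)benzene-1,4-diol F9, and Ag2O then gives 2-ethoxy-6-isopropoxy-3-(3-methylbut-2-en-1-yl)cyclohexa-2,5-diene-1,4-dione F10. Aqueous NaOH hydrolyses both vinylogous esters to 2,6-dihydroxy-3-(3-methylbut-2-en-1-yl)cyclohexa-2,5-diene-1,4-dione F11. Knoevenagel condensation with 3-methylbut-2-enal at the only free ring carbon and oxa-6π closure (ethylenediammonium diacetate, MeOH) give 17, the para-quinone being the expected thermodynamic regioisomer.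

Step 10. The oxidant may attack the electron-rich tertiary allylic ethers, the acetic acid released may cleave them, or the phenol may be over-oxidised. The fallback sets out from 20 and comes back at 22 through 21; it introduces the para heteroatom as nitrogen under basic conditions. Azo coupling of 20 with 4-sulfobenzenediazonium (from 4-aminobenzenesulfonic acid, NaNO2, HCl) in aqueous Na2CO3/THF at 0 °C gives 4-[(E)-(4-hydroxy-5-{[(4-methoxybenzyl)oxy]carbonyl}-2,3-bis[(2-methylbut-3-en-2-yl)oxy]phenyl)diazenyl]benzenesulfonic acid F12. Na2S2O4 cleaves the azo bond to 4-methoxybenzyl 5-amino-2-hydroxy-3,4-bis[(2-methylbut-3-en-2-yl)oxy]benzoate F13. Brief treatment with aqueous FeCl3 oxidises the para-aminophenol and hydrolyses the quinone imine to 21, which is reduced to 22 as in step 10.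

Further compounds
F1 | step 15 | 7-chloro-2,2-dimethyl-6-(3-methylbut-2-en-1-yl)-2H-chromene-5,8-dione | CC(C)=CCC1=C(Cl)C(=O)C2=C(C=CC(C)(C)O2)C1=O
F2 | step 15 | 4-methoxybenzyl 2-hydroxy-5-[(4-methoxybenzyl)oxy]-3,4-bis[(2-methylbut-3-en-2-yl)oxy]benzoate | COc1ccc(COC(=O)c2cc(OCc3ccc(OC)cc3)c(OC(C)(C)C=C)c(OC(C)(C)C=C)c2O)cc1
F3 | step 15 | 4-methoxybenzyl 2-{[2,2-dimethyl-6-(3-methylbut-2-en-1-yl)-5,8-dioxo-5,8-dihydro-2H-chromen-7-yl]oxy}-5-[(4-methoxybenzyl)oxy]-3,4-bis[(2-methylbut-3-en-2-yl)oxy]benzoate | COc1ccc(COC(=O)c2cc(OCc3ccc(OC)cc3)c(OC(C)(C)C=C)c(OC(C)(C)C=C)c2OC2=C(CC=C(C)C)C(=O)C3=C(OC(C)(C)C=C3)C2=O)cc1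
F4 | step 15 | 4-methoxybenzyl 7-{[2,2-dimethyl-6-(3-methylbut-2-en-1-yl)-5,8-dioxo-5,8-dihydro-2H-chromen-7-yl]oxy}-1-[(4-methoxybenzyl)oxy]-5,5-dimethyl-3-(3-methylbut-2-en-1-yl)-2-oxo-4-oxatricyclo[4.3.1.0(3,7)]dec-8-ene-8-carboxylate (formed as racemate; resolved enantiomer drawn) | COc1ccc(COC(=O)C2=C[C@]3(OCc4ccc(OC)cc4)C[C@H]4C(C)(C)O[C@@](CC=C(C)C)(C3=O)[C@@]24OC2=C(CC=C(C)C)C(=O)C3=C(OC(C)(C)C=C3)C2=O)cc1
F5 | step 15 | 7-{[2,2-dimethyl-6-(3-methylbut-2-en-1-yl)-5,8-dioxo-5,8-dihydro-2H-chromen-7-yl]oxy}-1-hydroxy-5,5-dimethyl-3-(3-methylbut-2-en-1-yl)-2-oxo-4-oxatricyclo[4.3.1.0(3,7)]dec-8-ene-8-carboxylic acid | OC(=O)C1=C[C@]2(O)C[C@H]3C(C)(C)O[C@@](CC=C(C)C)(C2=O)[C@@]13OC1=C(CC=C(C)C)C(=O)C2=C(OC(C)(C)C=C2)C1=O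
F6 | step 2 | 4-hydroxy-2,3-diisopropoxycyclobut-2-en-1-one | CC(C)OC1=C(OC(C)C)C(O)C1=O
F7 | step 2 | 3-isopropoxycyclobut-3-ene-1,2-dione | CC(C)OC1=CC(=O)C1=O
F8 | step 2 | 4-[(1Z)-1-ethoxy-5-methylhexa-1,4-dien-1-yl]-4-hydroxy-3-isopropoxycyclobut-2-en-1-one | CCO/C(=C\CC=C(C)C)C1(O)C(OC(C)C)=CC1=O
F9 | step 2 | 2-ethoxy-6-isopropoxy-3-(3-methylbut-2-en-1-yl)benzene-1,4-diol | CCOc1c(CC=C(C)C)c(O)cc(OC(C)C)c1O
F10 | step 2 | 2-ethoxy-6-isopropoxy-3-(3-methylbut-2-en-1-yl)cyclohexa-2,5-diene-1,4-dione | CCOC1=C(CC=C(C)C)C(=O)C=C(OC(C)C)C1=O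
F11 | step 2 | 2,6-dihydroxy-3-(3-methylbut-2-en-1-yl)cyclohexa-2,5-diene-1,4-dione | CC(C)=CCC1=C(O)C(=O)C(O)=CC1=O
F12 | step 10 | 4-[(E)-(4-hydroxy-5-{[(4-methoxybenzyl)oxy]carbonyl}-2,3-bis[(2-methylbut-3-en-2-yl)oxy]phenyl)diazenyl]benzenesulfonic acid | COc1ccc(COC(=O)c2cc(/N=N/c3ccc(cc3)S(O)(=O)=O)c(OC(C)(C)C=C)c(OC(C)(C)C=C)c2O)cc1
F13 | step 10 | 4-methoxybenzyl 5-amino-2-hydroxy-3,4-bis[(2-methylbut-3-en-2-yl)oxy]benzoate | COc1ccc(COC(=O)c2cc(N)c(OC(C)(C)C=C)c(OC(C)(C)C=C)c2O)cc1
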